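## Structural features

The target 12 is (6R,11S)-3-methoxy-2,4,4-trimethyl-8-(4-methylpent-3-en-1-yl)-11-(propan-2-yl)spiro[5.5]undeca-2,8-diene-1,5-dione, C24H36O3, and this numbering is used throughout. Ring A (C1–C6) is a β-triketone fixed as its methyl enol ether: C1=O is conjugated with C2(Me)=C3(OMe), C4 carries the gem-dimethyl group, and C5=O is an isolated ketone. Ring B (C6–C11) is a cyclohexene with the trisubstituted alkene C8=C9, the homoprenyl chain on C8 and the isopropyl group on C11. The rings share only C6, a quaternary carbon flanked by both carbonyl groups and bonded to the second stereocentre C11. On ring B the isopropyl group is cis to C1 and trans to C5.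

The real difficulty is that C6 is stereogenic only because the two arms of ring A differ further out (C2 is sp2 with one methyl, C4 is sp3 with two). C1=O and C5=O look alike to any reagent, so a planar C6 (enolate or alkylidene) offers two nearly equivalent orientations. A second trap is that the chain sits on C8, which is 1,3 to C6 and not 1,4 as the usual orientation of a 2-substituted diene would place it.

The fragile groups are the acid-labile enol ether, the non-enolisable 1,3-diketone units around C5 (cleaved by nucleophilic base) and two acid-sensitive trisubstituted alkenes. The key step exploits the array O=C5–C6–C7–C8=C9. This γ,δ-unsaturated ketone spans both rings and is the retron of a [3,3] shift from oxygen to carbon.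

## Logic of the disconnections

**12 ⇒ 11.**
- Cut: C6–C7 is cut, the oxygen of C5 is reconnected to C9, and the alkene moves from C8=C9 to C7=C8. In one sentence, the route is a thermal [3,3] ring switch of the oxygen-bridged isomer 11. That sentence does not fit a cycloaddition route.
- Reason: the bridge runs through one specific carbonyl oxygen, so the C1/C5 ambiguity becomes a matter of constitution and no longer of face selectivity.
- Gain: the quaternary spiro centre and the carbocycle are replaced by a fused dihydropyran with two tertiary, 1,3-related centres, and no reagent is needed. The mechanism also fixes the chain on C8.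
- Demand: 11 must carry the bridge on the C5 oxygen, and its alkenyl and isopropyl groups must be cis (2R,4S).
- Chromene numbering of 11 against the target: C2 = C9, C3 = C10, C4 = C11, C4a = C6, C5 = C1, C6 = C2, C7 = C3, C8 = C4, C8a = C5.

**11 ⇒ 10.**
- Cut: the O–CH3 bond on C3.
- Reason: the free vinylogous acid is the direct product of a ring closure.
- Gain: one protecting-group-free functional step.
- Demand: methylation must go to the oxygen on C3 and not to the one on C1.

**10 ⇒ 9.**
- Cut: C1–C2, which opens ring A.
- Reason: if ring A is closed only after the pyran exists, C1 is still an ester when the bridge is made and cannot compete for it.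
- Gain: ring A becomes an acyclic tricarbonyl chain.
- Demand: the CH2 of the ethyl ketone must be the only enolisable site, and it must lie cis to the ester across the enol ether double bond. Both hold by structure.

**9 ⇒ 8.**
- Cut: the O–C9 bond.
- Reason: the oxygen then comes from the C5 ketone enolate, so the hindered C5 carbon is never attacked and the carbinol never acts as a nucleophile towards the ester.
- Gain: an open chain.
- Demand: clean inversion at C9 and O-selectivity.

**8 ⇒ 7 + 5.**
- Cut: C8–C9.
- Reason: the whole C7–C8 unit with its chain arrives as one alkenyl fragment.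
- Gain: convergence.
- Demand: aldehyde-selective addition in the presence of two ketones and an ester, with reagent control of the carbinol centre.

**7 ⇒ 3 + 6.**
- Cut: C6–C11.
- Reason: it is a 1,5-dicarbonyl relation, and C11 is the only centre that must be made from achiral material.
- Gain: two simple achiral pieces.
- Demand: high face selectivity at a β-isopropyl enal.

**3 ⇒ 1 + 2.**
- Cut: C3–C4.
- Reason: this creates the gem-dimethyl quaternary carbon by acylation of a tertiary carbanion.
- Gain: two commercial compounds.
- Demand: γ-selective over α-selective reaction.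

**5 ⇒ 4.**
- Cut: the C–O bond of the triflate.
- Gain: a commercial methyl ketone.
- Demand: kinetic enolisation at the methyl group.

## Other disconnections considered

Alternative 1: C6–C7 and C10–C11 are cut together. The forward step is an intermolecular Diels–Alder reaction of myrcene A2 with the isobutylidene dione A1. This is the first idea that comes to mind, and it fails on four structural grounds.
- The largest HOMO coefficient of a 2-substituted diene lies on C1, which should bond to the β-carbon of A1. The chain then ends on C9 (regioisomer A3), not on C8.
- A1 is also a 1-oxadiene, so addition across the vinyl group of A2 competes with the all-carbon mode.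
- The configuration of C6 relative to C11 would be set by the alkene geometry of A1. Its two flanking carbonyl groups are almost equal and its geometry is labile.
- A chiral Lewis acid bound to A1 cannot tell C1=O from C5=O, so absolute control has no handle.

Alternative 2: C6–C7 alone is cut in the polar sense. In the forward step Pd(PPh3)4 ionises the allylic carbonate A4, and the dione enolate closes ring B at the CH2 terminus (intramolecular Tsuji–Trost alkylation). The regiochemistry of the alkene would be correct. Once the enolate is free, however, rotation about C6–C11 exchanges the C1 and C5 flanks. The two rotamers differ only remotely, so C6 has no reliable control element. O-alkylation is also reversible under these conditions and feeds the same uncontrolled manifold. A4 further needs a ring A dione with a regiodefined enol ether, which costs more steps than 9.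

Alternative 3: C8=C9 is cut. The forward step is ring-closing metathesis of the diene A5 with the second-generation Grubbs catalyst. The closure itself is plausible, although it must join a 1,1-disubstituted alkene next to a quaternary carbon. The problem of C6 is only moved back to the C-alkylation of a 2-substituted dione. There the same rotamer ambiguity applies, O-alkylation competes, and two extra carbon–carbon bond formations are needed. The plan is longer and leaves the hardest stereocentre unsolved.

Key step: step 8

Assumption: 7 and 8 are drawn as open-chain tricarbonyl compounds, although they may rest partly in cyclic hemiacetal forms. Their carbon between ester and ketone (future C6) is a labile epimer mixture that becomes sp2 in 9.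

## Steps

Step 1
Reactants: 1 methyl 4-methyl-3-oxopentanoate; 2 propanoyl chloride
Product: 3 methyl 4,4-dimethyl-3,5-dioxoheptanoate
Conditions: NaH, THF, 0 °C; n-BuLi, 0 °C; then 2, −78 to −40 °C; aq. NH4Cl
Reagents that add atoms: none
Why: γ-Acylation of a β-ketoester dianion; the second, more basic carbanion at the tertiary γ-carbon attacks the acid chloride, forming C3–C4 and the gem-dimethyl carbon, while the remaining enolate shields the ester and the future C6.

Step 2
Reactants: 4 6-methylhept-5-en-2-one
Product: 5 6-methylhepta-1,5-dien-2-yl trifluoromethanesulfonate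
Conditions: LiN(iPr)2, THF, −78 °C; PhNTf2, −78 °C to rt; aq. NH4Cl
Reagents that add atoms: N-phenylbis(trifluoromethanesulfonimide), O=S(=O)(C(F)(F)F)N(c1ccccc1)S(=O)(=O)C(F)(F)F
Why: Kinetic enolisation of a methyl ketone at the CH3 group followed by O-sulfonylation gives the 1,1-disubstituted alkenyl triflate; the trisubstituted alkene is inert.

Step 3
Reactants: 3 methyl 4,4-dimethyl-3,5-dioxoheptanoate; 6 (E)-4-methylpent-2-enal
Product: 7 methyl 4,4-dimethyl-2-[(3S)-4-methyl-1-oxopentan-3-yl]-3,5-dioxoheptanoate (epimer mixture at C2 of the heptanoate)
Conditions: (S)-α,α-diphenylprolinol trimethylsilyl ether (20 mol %), PhCO2H (20 mol %), toluene, 0 °C to rt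
Reagents that add atoms: none
Why: Iminium-catalysed asymmetric Michael addition of a 1,3-dicarbonyl compound to an enal; the diphenyl(silyloxy)methyl group of the S catalyst shields one face of the E, s-trans iminium ion, so the carbon nucleophile takes the open face and sets C11 as S. The hindered ethyl ketone and the ester are spectators.

Step 4
Reactants: 7 methyl 4,4-dimethyl-2-[(3S)-4-methyl-1-oxopentan-3-yl]-3,5-dioxoheptanoate; 5 6-methylhepta-1,5-dien-2-yl trifluoromethanesulfonate
Product: 8 methyl 2-[(3S,5S)-5-hydroxy-2,10-dimethyl-6-methylideneundec-9-en-3-yl]-4,4-dimethyl-3,5-dioxoheptanoate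
Conditions: CrCl2 (4 equiv), NiCl2 (2 mol %), N-[2-(4-isopropyl-4,5-dihydro-1,3-oxazol-2-yl)-6-methylphenyl]methanesulfonamide (single antipode, 4.4 equiv), Et3N, THF, rt; aq. EDTA
Reagents that add atoms: none
Why: Nozaki–Hiyama–Kishi coupling; the alkenylchromium species formed through nickel catalysis adds to aldehydes only and is weakly basic, so ketones, ester and the acidic CH should survive. The chiral sulfonamide on chromium sets the carbinol by reagent control, and the antipode that gives 5S is to be fixed on a model aldehyde.

Step 5
Reactants: 8 methyl 2-[(3S,5S)-5-hydroxy-2,10-dimethyl-6-methylideneundec-9-en-3-yl]-4,4-dimethyl-3,5-dioxoheptanoate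
Product: 9 methyl (2R,4S)-6-(2-methyl-3-oxopentan-2-yl)-2-(6-methylhepta-1,5-dien-2-yl)-4-(propan-2-yl)-3,4-dihydro-2H-pyran-5-carboxylate
Conditions: PPh3, DIAD, toluene (0.01 M), 0 °C to rt
Reagents that add atoms: none
Why: Intramolecular Mitsunobu O-alkylation of a β-ketoester; the ketone oxygen of the enolate displaces the activated carbinol in a 6-exo-tet closure with inversion (5S to 2R), which gives the cis-2,4 pyran, whereas C-alkylation would need a cyclobutane. Only the future C5 ketone shares the enolate with the ester, so the bridge cannot end on another ketone, and the hindered C5 carbon is never attacked.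

Step 6
Reactants: 9 methyl (2R,4S)-6-(2-methyl-3-oxopentan-2-yl)-2-(6-methylhepta-1,5-dien-2-yl)-4-(propan-2-yl)-3,4-dihydro-2H-pyran-5-carboxylate
Product: 10 (2R,4S)-7-hydroxy-6,8,8-trimethyl-2-(6-methylhepta-1,5-dien-2-yl)-4-(propan-2-yl)-3,4-dihydro-2H-chromen-5(8H)-one
Conditions: KOtBu (1.2 equiv), THF, 0 °C to rt; cold 0.5 M HCl to pH 4
Reagents that add atoms: none
Why: Dieckmann condensation; the CH2 of the ethyl ketone is the only enolisable position and is held cis to the ester across the tetrasubstituted alkene, so a 6-(enolexo)-exo-trig closure forms C1–C2. Deprotonation of the resulting vinylogous acid drives the equilibrium, and neither stereocentre is acidic.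

Step 7
Reactants: 10 (2R,4S)-7-hydroxy-6,8,8-trimethyl-2-(6-methylhepta-1,5-dien-2-yl)-4-(propan-2-yl)-3,4-dihydro-2H-chromen-5(8H)-one
Product: 11 (2R,4S)-7-methoxy-6,8,8-trimethyl-2-(6-methylhepta-1,5-dien-2-yl)-4-(propan-2-yl)-3,4-dihydro-2H-chromen-5(8H)-one
Conditions: TMSCHN2, toluene/MeOH 4:1, 0 °C
Reagents that add atoms: (trimethylsilyl)diazomethane, C[Si](C)(C)C=[N+]=[N-]
Why: O-methylation of a vinylogous acid by a diazoalkane under non-basic conditions, which excludes C-methylation. The cross-conjugated tautomer with both oxygen substituents next to the gem-dimethyl carbon is the usual resting form of 4,4-dimethyl-3,5-dioxygenated cyclohexadienones, and the peri isopropyl group shields the other oxygen, so the 7-methoxy isomer is expected.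

Step 8
Reactants: 11 (2R,4S)-7-methoxy-6,8,8-trimethyl-2-(6-methylhepta-1,5-dien-2-yl)-4-(propan-2-yl)-3,4-dihydro-2H-chromen-5(8H)-one
Product: 12 (6R,11S)-3-methoxy-2,4,4-trimethyl-8-(4-methylpent-3-en-1-yl)-11-(propan-2-yl)spiro[5.5]undeca-2,8-diene-1,5-dione
Conditions: degassed o-xylene (0.02 M), BHT (5 mol %), base-washed sealed tube, 175 °C
Reagents that add atoms: none
Why: Claisen rearrangement, concerted and suprafacial: the allyl vinyl ether C4a=C8a–O1–C2–C(=CH2) of 11 passes through the only geometry the ring allows, a boat-like array resembling bicyclo[2.2.2]octane with C2 and C4a as bridgeheads, in which O1–C2 breaks while the exocyclic CH2 bonds to C4a. The closest known reactions are the thermal conversion of 2-vinyl-3,4-dihydro-2H-pyrans into cyclohex-3-enyl carbonyl compounds and the rearrangement of 3-allyloxy-2-alkylcyclohex-2-enones into 2-allyl-2-alkylcyclohexane-1,3-diones. Ring B closes as a six-membered carbocycle by a ring switch (6-endo attack of C4a on the 1,1-disubstituted alkene) at the expense of the six-membered oxacycle, and the mechanism leaves the alkene at C8=C9, so the chain can only end 1,3 to C6. The one new stereocentre, C6, is controlled by two elements fixed beforehand: the 2R centre holds the alkenyl group over one face of C4a, and the bridging oxygen marks C8a as the future C5, so C5 ends trans and C1 cis to the isopropyl group, which is 6R, while C11 is a spectator. The step needs periselectivity over a [1,3] shift, cycloreversion and C–O heterolysis: the [1,3] product would be a cyclobutane, and breaking two bonds or separating charge in an apolar solvent should cost more than the cyclic six-electron path. The driving force is the new C5=O bond, which should outweigh the loss of one vinylogous ester conjugation and the crowding at C6. No reagent is present, so the enol ether, the alkenes and the base-sensitive 1,3-diketone are not at risk.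

## Compound list

1 | methyl 4-methyl-3-oxopentanoate | COC(=O)CC(=O)C(C)C | starting material
2 | propanoyl chloride | CCC(=O)Cl | starting material
3 | methyl 4,4-dimethyl-3,5-dioxoheptanoate | COC(=O)CC(=O)C(C)(C)C(=O)CC | intermediate
4 | 6-methylhept-5-en-2-one | CC(=O)CCC=C(C)C | starting material
5 | 6-methylhepta-1,5-dien-2-yl trifluoromethanesulfonate | C=C(CCC=C(C)C)OS(=O)(=O)C(F)(F)F | intermediate
6 | (E)-4-methylpent-2-enal | CC(C)/C=C/C=O | starting material
7 | methyl 4,4-dimethyl-2-[(3S)-4-methyl-1-oxopentan-3-yl]-3,5-dioxoheptanoate | COC(=O)C([C@@H](CC=O)C(C)C)C(=O)C(C)(C)C(=O)CC | intermediate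
8 | methyl 2-[(3S,5S)-5-hydroxy-2,10-dimethyl-6-methylideneundec-9-en-3-yl]-4,4-dimethyl-3,5-dioxoheptanoate | COC(=O)C([C@@H](C[C@H](O)C(=C)CCC=C(C)C)C(C)C)C(=O)C(C)(C)C(=O)CC | intermediate
9 | methyl (2R,4S)-6-(2-methyl-3-oxopentan-2-yl)-2-(6-methylhepta-1,5-dien-2-yl)-4-(propan-2-yl)-3,4-dihydro-2H-pyran-5-carboxylate | COC(=O)C1=C(O[C@H](C[C@H]1C(C)C)C(=C)CCC=C(C)C)C(C)(C)C(=O)CC | intermediate
10 | (2R,4S)-7-hydroxy-6,8,8-trimethyl-2-(6-methylhepta-1,5-dien-2-yl)-4-(propan-2-yl)-3,4-dihydro-2H-chromen-5(8H)-one | CC1=C(O)C(C)(C)C2=C(C1=O)[C@H](C(C)C)C[C@@H](O2)C(=C)CCC=C(C)C | intermediate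
11 | (2R,4S)-7-methoxy-6,8,8-trimethyl-2-(6-methylhepta-1,5-dien-2-yl)-4-(propan-2-yl)-3,4-dihydro-2H-chromen-5(8H)-one | CC1=C(OC)C(C)(C)C2=C(C1=O)[C@H](C(C)C)C[C@@H](O2)C(=C)CCC=C(C)C | intermediate
12 | (6R,11S)-3-methoxy-2,4,4-trimethyl-8-(4-methylpent-3-en-1-yl)-11-(propan-2-yl)spiro[5.5]undeca-2,8-diene-1,5-dione | COC1=C(C)C(=O)[C@]2(CC(CCC=C(C)C)=CC[C@H]2C(C)C)C(=O)C1(C)C | target

## Step count and least certain steps

Total step count: 8. Longest linear sequence: 7 (steps 1, 3, 4, 5, 6, 7, 8).

**Step 8 (key step).**
- Risk: the boat-like transition state brings the CH2 group in on the face that also carries the isopropyl group, so the temperature needed may be high. At that temperature, cycloreversion of the dihydropyran or heterolysis of the allylic C–O bond could compete. Either would erase the stereochemical information held by the bridge and allow recombination in another orientation.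
- Fallback (from 9, back at 12): the [3,3] shift is moved forward to the monocyclic stage. There the enol ether is twisted out of conjugation by its tertiary alkyl neighbour and the heterodiene that cycloreversion would release is less stabilised. Heating 9 in o-xylene should give the rearranged cyclohexene keto ester F1, in which C1 (ester) and C5 (ketone) stay chemically distinct. Dieckmann closure with KOtBu then gives the spiro vinylogous acid F2. Methylation with TMSCHN2, now steered by the isopropyl group that lies cis to C1 and shields its oxygen, leads to 12.

**Step 5.**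
- Risk: the tricarbonyl CH may be too weakly acidic for smooth betaine protonation. The activated secondary allylic carbinol may lose a proton to give a conjugated diene or react with allylic transposition. Lactonisation of the δ-hydroxy ester could also set in before activation.
- Fallback (from 7, back at 9): the bond is made at the other carbon with retention. Step 4 is run with the antipodal ligand to give the 5R carbinol F3. It is closed by acid-catalysed ketalisation and elimination (camphorsulfonic acid, HC(OMe)3, MeOH, then warm toluene). The carbinol C–O bond stays untouched, and methanol as cosolvent holds the methyl ester against lactonisation.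

**Step 4.**
- Risk: reagent control may be mismatched with the resident C11 centre and give poor facial selectivity. The acidic tricarbonyl CH may protonate the alkenylchromium species. The chromium alkoxide may attack the ester.
- Fallback (from 7, back at 8): the centre is set by reduction instead of addition. Ligand-free coupling of 7 and 5 with CrCl2 and catalytic NiCl2 in DMF gives the C5-epimeric carbinol mixture F4. Dess–Martin periodinane oxidises it to the α-methylene enone F5. Corey–Bakshi–Shibata reduction with the (R)-methyl oxazaborolidine and catecholborane at −40 °C, with the branched alkenyl group as the large substituent, should give 8.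

**Step 7.**
- Risk: methylation of the ambident vinylogous acid may take place on the oxygen of C5 (chromene numbering), because both oxygens are flanked by substituents on each side.
- Fallback (from 10, back at 10): the single pass is replaced by a correcting loop. The mis-methylated linear dienone F6 is separated, cleaved back to 10 by vinylogous ester saponification with aqueous LiOH in THF, and resubmitted. Material is thereby funnelled into 11 without loss of the stereocentres.

**Step 3.**
- Risk: a β-isopropyl enal and a bulky donor may react slowly, so that retro-Michael equilibration erodes the enantiomeric purity, or 1,2-addition with condensation takes over.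
- Fallback (from 3, back at 7): the polarity is reversed. Knoevenagel condensation of 3 with isobutyraldehyde (piperidinium acetate) gives the isobutylidene tricarbonyl compound F7. An enamine-catalysed Michael addition of acetaldehyde follows, using the diphenylprolinol silyl ether antipode that gives 3S, and delivers 7.

## Further compounds

F1 | step 8 | methyl (1S,6S)-1-(2,2-dimethyl-3-oxopentanoyl)-3-(4-methylpent-3-en-1-yl)-6-(propan-2-yl)cyclohex-3-ene-1-carboxylate | COC(=O)[C@]1(CC(CCC=C(C)C)=CC[C@H]1C(C)C)C(=O)C(C)(C)C(=O)CC
F2 | step 8 | (6R,11S)-3-hydroxy-2,4,4-trimethyl-8-(4-methylpent-3-en-1-yl)-11-(propan-2-yl)spiro[5.5]undeca-2,8-diene-1,5-dione | OC1=C(C)C(=O)[C@]2(CC(CCC=C(C)C)=CC[C@H]2C(C)C)C(=O)C1(C)C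
F3 | step 5 | methyl 2-[(3S,5R)-5-hydroxy-2,10-dimethyl-6-methylideneundec-9-en-3-yl]-4,4-dimethyl-3,5-dioxoheptanoate | COC(=O)C([C@@H](C[C@@H](O)C(=C)CCC=C(C)C)C(C)C)C(=O)C(C)(C)C(=O)CC
F4 | step 4 | methyl 2-[(3S)-5-hydroxy-2,10-dimethyl-6-methylideneundec-9-en-3-yl]-4,4-dimethyl-3,5-dioxoheptanoate (both C5 epimers) | COC(=O)C([C@@H](CC(O)C(=C)CCC=C(C)C)C(C)C)C(=O)C(C)(C)C(=O)CC
F5 | step 4 | methyl 2-[(3S)-2,10-dimethyl-6-methylidene-5-oxoundec-9-en-3-yl]-4,4-dimethyl-3,5-dioxoheptanoate | COC(=O)C([C@@H](CC(=O)C(=C)CCC=C(C)C)C(C)C)C(=O)C(C)(C)C(=O)CC
F6 | step 7 | (2R,4S)-5-methoxy-6,8,8-trimethyl-2-(6-methylhepta-1,5-dien-2-yl)-4-(propan-2-yl)-3,4-dihydro-2H-chromen-7(8H)-one | COC1=C(C)C(=O)C(C)(C)C2=C1[C@H](C(C)C)C[C@@H](O2)C(=C)CCC=C(C)C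
F7 | step 3 | methyl 4,4-dimethyl-2-(2-methylpropylidene)-3,5-dioxoheptanoate | COC(=O)C(=CC(C)C)C(=O)C(C)(C)C(=O)CC
A1 | alternative 1 | 5-methoxy-4,6,6-trimethyl-2-(2-methylpropylidene)cyclohex-4-ene-1,3-dione | COC1=C(C)C(=O)C(=CC(C)C)C(=O)C1(C)C
A2 | alternative 1 | myrcene (7-methyl-3-methylideneocta-1,6-diene) | C=CC(=C)CCC=C(C)C
A3 | alternative 1 | 3-methoxy-2,4,4-trimethyl-9-(4-methylpent-3-en-1-yl)-11-(propan-2-yl)spiro[5.5]undeca-2,8-diene-1,5-dione | COC1=C(C)C(=O)C2(CC=C(CCC=C(C)C)CC2C(C)C)C(=O)C1(C)C
A4 | alternative 2 | (5S)-5-(4-methoxy-3,5,5-trimethyl-2,6-dioxocyclohex-3-en-1-yl)-6-methyl-2-(4-methylpent-3-en-1-yl)hept-2-en-1-yl methyl carbonate | COC1=C(C)C(=O)C([C@@H](CC=C(COC(=O)OC)CCC=C(C)C)C(C)C)C(=O)C1(C)C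
A5 | alternative 3 | (2R)-5-methoxy-4,6,6-trimethyl-2-[(3S)-2-methylhex-5-en-3-yl]-2-(6-methyl-2-methylidenehept-5-en-1-yl)cyclohex-4-ene-1,3-dione | COC1=C(C)C(=O)[C@@](CC(=C)CCC=C(C)C)([C@@H](CC=C)C(C)C)C(=O)C1(C)C
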